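**Overview**

- Cuts: the C15–C5' bond first (vinylogous aldol; C5' is the oxygen-bearing ring carbon of the butenolide), then C13=C14 (two-carbon formyl olefination of a C13 methyl ketone). The carboxyl carbon C18 is then traced back through an 18,6α-lactone and a 6α,18-ether to a plain 4α-methyl group, which leads to (+)-larixol.
- Enabling feature: the 6α-oxygen on C6 (ring B) and C18 on C4 (ring A) are both equatorial and flank the ring-fusion carbon C5. Along O6–C6–C5–C4–C18 an O6 radical can reach only the 4α-methyl hydrogens and then close a five-membered ether onto that carbon.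
- Forward order: rings A and B come with larixol. The side chain is cut to the methyl ketone, the 8(17)-alkene becomes a spiro-epoxide, the 6α,18-tetrahydrofuran is closed and oxidized to the lactone, and the epoxide is reduced to the C8 methyl carbinol. The lactone is then opened and protected, C14–C15 are added, and the preformed butenolide ring is attached last.
- Stereochemistry: C5, C6, C9 and C10 from larixol; C8 from α-face epoxidation and reduction at C17; C4 from the key step; 13E from the olefination; C15 and C5' together from a catalytic asymmetric vinylogous Mukaiyama aldol.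

Key step: step 3

Assumption: the titanium catalyst made from (R)-BINOL, (R)-1,1'-bi-2-naphthol, is taken to direct the silyloxyfuran to the Re face of the C15 aldehyde, the usual sense for titanium binaphtholate additions to aldehydes. If a test on 3-methylbut-2-enal shows the opposite sense, (S)-BINOL is used with nothing else changed.

**Route**

Step 1
Reactants: 1 (+)-larixol
Product: 2 6α-hydroxy-14,15-dinorlabd-8(17)-en-13-one
Conditions: KMnO4, MgSO4, acetone–H2O, 0 °C to rt
Reagents that add atoms: none
Why: Permanganate oxidative cleavage of the tertiary vinyl carbinol (dihydroxylation of the vinyl group, then glycol cleavage) should leave C13 as the methyl ketone, a degradation established for labdane vinyl carbinols, while the hindered 8(17)-alkene and the peri-shielded 6α-hydroxyl react more slowly in the buffered medium; no stereocentre is formed.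

Step 2
Reactants: 2 6α-hydroxy-14,15-dinorlabd-8(17)-en-13-one
Product: 3 8α,17-epoxy-6α-hydroxy-14,15-dinorlabdan-13-one
Conditions: mCPBA, NaHCO3, CH2Cl2, 0 °C
Reagents that add atoms: mCPBA (3-chloroperoxybenzoic acid), O=C(OO)c1cccc(Cl)c1
Why: Prilezhaev epoxidation of the exocyclic alkene should occur from the α face, where the peracid approaches equatorially and avoids the axial C10 methyl that guards the β face, so that oxygen becomes 8α and C17 8β (this sets C8), while buffer and low temperature hold back Baeyer–Villiger oxidation of the ketone and any minor β-epoxide is removed by chromatography.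

Step 3
Reactants: 3 8α,17-epoxy-6α-hydroxy-14,15-dinorlabdan-13-one
Product: 6 6α,18:8α,17-diepoxy-14,15-dinorlabdan-13-one, via 6α-hypoiodite 4 (not isolated), via 18-iodo-6α-alcohol 5 (not isolated)
Conditions: PhI(OAc)2, I2, cyclohexane–CH2Cl2, tungsten lamp, 25 °C
Reagents that add atoms: none
Why: Acetyl hypoiodite, formed from PhI(OAc)2 and I2, converts 3 into hypoiodite 4; visible light cleaves its O–I bond, the 6α-alkoxy radical takes a hydrogen from C18 through a six-membered transition state (O6–C6–C5–C4–C18–H), the C18 radical is iodinated to 5, and O6 then displaces iodide. The closest known reaction type is the Suárez hypoiodite reaction, as in the conversion of steroidal 6β-alcohols into 6β,19-ethers. The one new ring, the tetrahydrofuran O6–C6–C5–C4–C18, closes by 5-exo-tet substitution at C18 and is trans-fused to rings A and B. The one new stereocentre, C4, is fixed by the rigid trans-decalin (C5 and C10 from larixol): only the equatorial 4α-methyl lies in peri contact with the equatorial 6α-oxygen, so it becomes C18 and the axial 4β-methyl stays as C19. The step needs site selectivity (C18 over C19, C20 and the epoxide methylene) and hydrogen transfer faster than β-scission of C5–C6; the short O6···C18 distance should secure both, and 3 offers the iodine reagents no second hydroxyl and no alkene.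

Step 4
Reactants: 6 6α,18:8α,17-diepoxy-14,15-dinorlabdan-13-one
Product: 7 8α,17-epoxy-13-oxo-14,15-dinorlabdan-18,6α-olide
Conditions: RuCl3·xH2O (cat.), NaIO4, pH 7 phosphate buffer, EtOAc–MeCN–H2O, rt
Reagents that add atoms: sodium periodate (terminal source of the carbonyl oxygen, delivered through ruthenium tetroxide), [Na+].[O-]I(=O)(=O)=O
Why: Ruthenium tetroxide oxidation of an ether α-methylene to the lactone should attack the exposed C18 methylene and not the C6 methine, whose hydrogen is axial on the β face between the axial methyls C19 and C20, while the neutral buffer keeps the spiro-epoxide closed; no stereocentre changes.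

Step 5
Reactants: 7 8α,17-epoxy-13-oxo-14,15-dinorlabdan-18,6α-olide
Product: 8 17-bromo-8α-hydroxy-13-oxo-14,15-dinorlabdan-18,6α-olide
Conditions: LiBr, AcOH, THF, rt
Reagents that add atoms: lithium bromide, [Li+].[Br-]
Why: Halohydrin formation by SN2 opening of the hydrogen-bond-activated epoxide should place bromide on the primary carbon C17 and leave the C8–O bond, hence the 8α configuration, untouched, the weak acid being too mild to open the lactone, ionize C8 or dehydrate the new hydroxy ketone.

Step 6
Reactants: 8 17-bromo-8α-hydroxy-13-oxo-14,15-dinorlabdan-18,6α-olide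
Product: 9 8α-hydroxy-13-oxo-14,15-dinorlabdan-18,6α-olide
Conditions: Bu3SnH, AIBN (cat.), toluene, 80 °C
Reagents that add atoms: none
Why: Radical-chain dehalogenation with tributyltin hydride should turn the bromomethyl group into the 8β-methyl group without touching ketone, lactone or tertiary alcohol, the primary radical being reduced faster than it can add to the distant carbonyl; no stereocentre is involved.

Step 7
Reactants: 9 8α-hydroxy-13-oxo-14,15-dinorlabdan-18,6α-olide
Product: 11 allyl 6α,8α-dihydroxy-13-oxo-14,15-dinorlabdan-18-oate, via potassium carboxylate 10 (not isolated)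
Conditions: KOH (1.1 equiv), MeOH–H2O, 50 °C; evaporate; allyl bromide, DMF, 0 °C to rt
Reagents that add atoms: potassium hydroxide, [K+].[OH-]; allyl bromide, C=CCBr
Why: Saponification of the strained trans-fused γ-lactone (acyl–oxygen cleavage, so the C6–O bond and the 6α configuration are kept) followed by SN2 O-alkylation of the carboxylate should give the allyl ester, the sequence staying basic to neutral so that neither relactonization nor acid-catalysed cyclodehydration of the 8-hydroxy 13-ketone is promoted; the crude ester is silylated at once.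

Step 8
Reactants: 11 allyl 6α,8α-dihydroxy-13-oxo-14,15-dinorlabdan-18-oate
Product: 12 allyl 13-oxo-6α,8α-bis(triethylsilyloxy)-14,15-dinorlabdan-18-oate
Conditions: TESOTf, 2,6-lutidine, CH2Cl2, −78 to 0 °C; aq. NaHCO3
Reagents that add atoms: triethylsilyl triflate, CC[Si](CC)(CC)OS(=O)(=O)C(F)(F)F
Why: Silyl triflate silylation, the standard method for hindered secondary and tertiary alcohols, should cap O6 (which can then no longer lactonize) and O8 (which can no longer close onto C13), any silyl enol ether formed at the methyl ketone reverting on aqueous work-up and silica gel.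

Step 9
Reactants: 12 allyl 13-oxo-6α,8α-bis(triethylsilyloxy)-14,15-dinorlabdan-18-oate; 13 diethyl [(E)-2-(cyclohexylamino)vinyl]phosphonate
Product: 15 allyl (13E)-15-oxo-6α,8α-bis(triethylsilyloxy)labd-13-en-18-oate, via N-cyclohexyl azadiene 14 (not isolated)
Conditions: NaH, THF, 0 °C to rt, then 50 °C; then AcOH–NaOAc buffer (pH 4.5), hexane, rt
Reagents that add atoms: water, O
Why: Horner–Wadsworth–Emmons formyl olefination, in which the sodium salt of the enamine phosphonate adds to the methyl ketone and loses diethyl phosphate to give the unsaturated imine that mild hydrolysis converts into the enal, should favour the 13E isomer through reversible addition (the larger C12 chain ends up trans to C15), the minor 13Z enal being removed by chromatography; the hindered allyl ester and the silyl ethers should survive base and buffer.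

Step 10
Reactants: 16 4-methylfuran-2(5H)-one
Product: 17 4-methyl-2-(trimethylsilyloxy)furan
Conditions: TMSOTf, Et3N, Et2O, 0 °C; distil
Reagents that add atoms: trimethylsilyl triflate, C[Si](C)(C)OS(=O)(=O)C(F)(F)F
Why: Soft enolization and O-silylation of the butenolide should give the aromatic 2-silyloxyfuran, the usual dienolate equivalent for vinylogous Mukaiyama aldol additions, the trimethylsilyl group being chosen because it transfers readily to the aldolate and is lost on work-up.

Step 11
Reactants: 15 allyl (13E)-15-oxo-6α,8α-bis(triethylsilyloxy)labd-13-en-18-oate; 17 4-methyl-2-(trimethylsilyloxy)furan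
Product: 19 allyl (13E,15S)-15-hydroxy-15-[(2S)-3-methyl-5-oxo-2,5-dihydrofuran-2-yl]-6α,8α-bis(triethylsilyloxy)labd-13-en-18-oate, via 15-O-trimethylsilyl ether 18 (not isolated)
Conditions: Ti(OiPr)4 (20 mol %), (R)-BINOL (20 mol %), 4 Å MS, Et2O, −20 °C; then aq. citric acid, THF, 0 °C
Reagents that add atoms: none
Why: Catalytic asymmetric vinylogous Mukaiyama aldol addition, in which the chiral titanium binaphtholate activates the aldehyde and furan C5 attacks C15 in 1,2-fashion (the β,β-disubstituted enal resists conjugate addition) through an open transition state, should favour the threo pair and, with the (R)-ligand exposing the Re face of the aldehyde, give 15S and 5'S, the labdane stereocentres being too remote to interfere; the brief acidic work-up removes the transferred trimethylsilyl group and should spare the hindered triethylsilyl ethers.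

Step 12
Reactants: 19 allyl (13E,15S)-15-hydroxy-15-[(2S)-3-methyl-5-oxo-2,5-dihydrofuran-2-yl]-6α,8α-bis(triethylsilyloxy)labd-13-en-18-oate
Product: 20 (13E,15S)-15-hydroxy-15-[(2S)-3-methyl-5-oxo-2,5-dihydrofuran-2-yl]-6α,8α-bis(triethylsilyloxy)labd-13-en-18-oic acid
Conditions: Pd(PPh3)4 (5 mol %), morpholine, THF, rt; pH 4 buffer work-up
Reagents that add atoms: none
Why: Tsuji–Trost deallylation, in which zerovalent palladium ionizes the allyl ester to a π-allyl complex that morpholine intercepts, is near-neutral and should spare the butenolide, the allylic alcohol and both silyl ethers; it is placed before desilylation so that an ester never faces the free 6α-hydroxyl.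

Step 13
Reactants: 20 (13E,15S)-15-hydroxy-15-[(2S)-3-methyl-5-oxo-2,5-dihydrofuran-2-yl]-6α,8α-bis(triethylsilyloxy)labd-13-en-18-oic acid
Product: 21 (13E,15S)-6α,8α,15-trihydroxy-15-[(2S)-3-methyl-5-oxo-2,5-dihydrofuran-2-yl]labd-13-en-18-oic acid
Conditions: HF·pyridine, pyridine, THF, 0 °C to rt
Reagents that add atoms: none
Why: Fluoride-driven cleavage of the two triethylsilyl ethers under pyridine buffering should free O6 and O8 without ionizing the C15 allylic alcohol or epimerizing the base-sensitive centre C5', and the free 6α-hydroxy acid is not expected to close the strained trans-fused lactone under these conditions.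

**Compound list**

1 | (+)-larixol, (13S)-labda-8(17),14-diene-6α,13-diol | C=C[C@@](C)(O)CC[C@@H]1[C@@]2(C)CCCC(C)(C)[C@@H]2[C@@H](O)CC1=C | starting material
2 | 6α-hydroxy-14,15-dinorlabd-8(17)-en-13-one | CC(=O)CC[C@@H]1[C@@]2(C)CCCC(C)(C)[C@@H]2[C@@H](O)CC1=C | intermediate
3 | 8α,17-epoxy-6α-hydroxy-14,15-dinorlabdan-13-one | CC(=O)CC[C@@H]1[C@@]2(C)CCCC(C)(C)[C@@H]2[C@@H](O)C[C@@]1(C3)O3 | intermediate
4 | 8α,17-epoxy-6α-(iodooxy)-14,15-dinorlabdan-13-one (hypoiodite) | CC(=O)CC[C@@H]1[C@@]2(C)CCCC(C)(C)[C@@H]2[C@@H](OI)C[C@@]1(C3)O3 | intermediate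
5 | 8α,17-epoxy-6α-hydroxy-18-iodo-14,15-dinorlabdan-13-one | CC(=O)CC[C@@H]1[C@@]2(C)CCC[C@@](C)(CI)[C@@H]2[C@@H](O)C[C@@]1(C3)O3 | intermediate
6 | 6α,18:8α,17-diepoxy-14,15-dinorlabdan-13-one | CC(=O)CC[C@@H]1[C@@]2(C)CCC[C@@](C)(CO4)[C@@H]2[C@@H]4C[C@@]1(C3)O3 | intermediate
7 | 8α,17-epoxy-13-oxo-14,15-dinorlabdan-18,6α-olide | CC(=O)CC[C@@H]1[C@@]2(C)CCC[C@@](C)(C(=O)O4)[C@@H]2[C@@H]4C[C@@]1(C3)O3 | intermediate
8 | 17-bromo-8α-hydroxy-13-oxo-14,15-dinorlabdan-18,6α-olide | CC(=O)CC[C@@H]1[C@@]2(C)CCC[C@@](C)(C(=O)O3)[C@@H]2[C@@H]3C[C@@]1(CBr)O | intermediate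
9 | 8α-hydroxy-13-oxo-14,15-dinorlabdan-18,6α-olide | CC(=O)CC[C@@H]1[C@@]2(C)CCC[C@@](C)(C(=O)O3)[C@@H]2[C@@H]3C[C@@]1(C)O | intermediate
10 | potassium 6α,8α-dihydroxy-13-oxo-14,15-dinorlabdan-18-oate | CC(=O)CC[C@@H]1[C@@]2(C)CCC[C@@](C)(C(=O)[O-])[C@@H]2[C@@H](O)C[C@@]1(C)O.[K+] | intermediate
11 | allyl 6α,8α-dihydroxy-13-oxo-14,15-dinorlabdan-18-oate | CC(=O)CC[C@@H]1[C@@]2(C)CCC[C@@](C)(C(=O)OCC=C)[C@@H]2[C@@H](O)C[C@@]1(C)O | intermediate
12 | allyl 13-oxo-6α,8α-bis(triethylsilyloxy)-14,15-dinorlabdan-18-oate | CC(=O)CC[C@@H]1[C@@]2(C)CCC[C@@](C)(C(=O)OCC=C)[C@@H]2[C@@H](O[Si](CC)(CC)CC)C[C@@]1(C)O[Si](CC)(CC)CC | intermediate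
13 | diethyl [(E)-2-(cyclohexylamino)vinyl]phosphonate | CCOP(=O)(OCC)/C=C/NC1CCCCC1 | starting material
14 | allyl (13E)-15-(cyclohexylimino)-6α,8α-bis(triethylsilyloxy)labd-13-en-18-oate | C1CCCCC1N=C/C=C(\C)CC[C@@H]1[C@@]2(C)CCC[C@@](C)(C(=O)OCC=C)[C@@H]2[C@@H](O[Si](CC)(CC)CC)C[C@@]1(C)O[Si](CC)(CC)CC | intermediate
15 | allyl (13E)-15-oxo-6α,8α-bis(triethylsilyloxy)labd-13-en-18-oate | O=C/C=C(\C)CC[C@@H]1[C@@]2(C)CCC[C@@](C)(C(=O)OCC=C)[C@@H]2[C@@H](O[Si](CC)(CC)CC)C[C@@]1(C)O[Si](CC)(CC)CC | intermediate
16 | 4-methylfuran-2(5H)-one | CC1=CC(=O)OC1 | starting material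
17 | 4-methyl-2-(trimethylsilyloxy)furan | Cc1coc(O[Si](C)(C)C)c1 | intermediate
18 | allyl (13E,15S)-15-[(2S)-3-methyl-5-oxo-2,5-dihydrofuran-2-yl]-6α,8α-bis(triethylsilyloxy)-15-(trimethylsilyloxy)labd-13-en-18-oate | CC1=CC(=O)O[C@@H]1[C@@H](O[Si](C)(C)C)/C=C(\C)CC[C@@H]1[C@@]2(C)CCC[C@@](C)(C(=O)OCC=C)[C@@H]2[C@@H](O[Si](CC)(CC)CC)C[C@@]1(C)O[Si](CC)(CC)CC | intermediate
19 | allyl (13E,15S)-15-hydroxy-15-[(2S)-3-methyl-5-oxo-2,5-dihydrofuran-2-yl]-6α,8α-bis(triethylsilyloxy)labd-13-en-18-oate | CC1=CC(=O)O[C@@H]1[C@@H](O)/C=C(\C)CC[C@@H]1[C@@]2(C)CCC[C@@](C)(C(=O)OCC=C)[C@@H]2[C@@H](O[Si](CC)(CC)CC)C[C@@]1(C)O[Si](CC)(CC)CC | intermediate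
20 | (13E,15S)-15-hydroxy-15-[(2S)-3-methyl-5-oxo-2,5-dihydrofuran-2-yl]-6α,8α-bis(triethylsilyloxy)labd-13-en-18-oic acid | CC1=CC(=O)O[C@@H]1[C@@H](O)/C=C(\C)CC[C@@H]1[C@@]2(C)CCC[C@@](C)(C(=O)O)[C@@H]2[C@@H](O[Si](CC)(CC)CC)C[C@@]1(C)O[Si](CC)(CC)CC | intermediate
21 | (13E,15S)-6α,8α,15-trihydroxy-15-[(2S)-3-methyl-5-oxo-2,5-dihydrofuran-2-yl]labd-13-en-18-oic acid (CNP0292216.1) | CC1=CC(=O)O[C@@H]1[C@@H](O)/C=C(\C)CC[C@@H]1[C@@]2(C)CCC[C@@](C)(C(=O)O)[C@@H]2[C@@H](O)C[C@@]1(C)O | target

**Step count**

Total steps: 13. Longest linear sequence: 12 steps (steps 1 to 9 and 11 to 13, from (+)-larixol); step 10 is a one-step side branch.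

**Steps most likely to fail**

Step 3. The 6α-alkoxy radical may cleave the C5–C6 bond (β-scission to the tertiary C5 radical) faster than it abstracts hydrogen, or the iodine reagents may open the spiro-epoxide. The fallback avoids an oxygen radical by hydroxyl-directed C–H silylation; it sets out from 3 and returns at 7.
- NaBH4 (MeOH, 0 °C) reduces the ketone of 3 to 8α,17-epoxy-14,15-dinorlabdane-6α,13-diol F1 (C13 epimers, of no consequence).
- Et2SiH2 with [Ir(cod)OMe]2 (cat.) in THF converts both hydroxyls into diethyl(hydrido)silyl ethers, giving 8α,17-epoxy-6α,13-bis(diethylsilyloxy)-14,15-dinorlabdane F2.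
- [Rh(cod)Cl]2 with 4,5-bis(diphenylphosphino)-9,9-dimethylxanthene and norbornene as hydrogen acceptor (THF, 100 °C) should insert the O6-bound silicon into a primary δ-C–H bond. Only the 4α-methyl is in reach, which would give the six-membered 6α-O–SiEt2–C18 oxasilinane F3; the C13 silyl ether has no primary C–H in range.
- Tamao–Fleming oxidation (H2O2, KHCO3, MeOH–THF) turns C18–Si into C18–OH and frees the other oxygens, giving 8α,17-epoxy-14,15-dinorlabdane-6α,13,18-triol F4.
- TEMPO (cat.) with excess PhI(OAc)2 in CH2Cl2 oxidizes the primary C18 alcohol first; O6 captures it as the lactol, which goes on to the lactone, and the C13 alcohol is oxidized back to the ketone. The product is 7.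

Step 11. The catalyst may discriminate weakly between the faces of a hindered β,β-disubstituted enal and a 4-substituted silyloxyfuran, or may turn over slowly. The fallback gives up catalyst control and moves the stereochemical decision to a separation; it sets out from 15 and 17 and returns at 19.
- BF3·OEt2 (1 equiv, CH2Cl2, −78 °C) promotes the same addition through the open transition state that favours the threo pair.
- This should give 19 together with its threo diastereomer, allyl (13E,15R)-15-hydroxy-15-[(2R)-3-methyl-5-oxo-2,5-dihydrofuran-2-yl]-6α,8α-bis(triethylsilyloxy)labd-13-en-18-oate F5.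
- Because the labdane core is a single enantiomer, the two are diastereomers and are separated by chromatography.

Step 9. E/Z selectivity at the new trisubstituted alkene may be low, and enolization of the methyl ketone by the basic reagent may stall conversion. The fallback fixes the geometry at a stable amide stage and then adjusts the oxidation level; it sets out from 12 and returns at 15.
- Horner–Wadsworth–Emmons reaction of 12 with diethyl [2-(methoxy(methyl)amino)-2-oxoethyl]phosphonate (NaH, THF, reflux) gives allyl (13E)-15-[methoxy(methyl)amino]-15-oxo-6α,8α-bis(triethylsilyloxy)labd-13-en-18-oate F6, from which any Z isomer is separated.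
- DIBAL-H (THF, −78 °C) reduces the Weinreb amide through its chelated tetrahedral intermediate faster than the hindered neopentyl-type allyl ester, giving enal 15.

Further compounds
F1 | step 3 | 8α,17-epoxy-14,15-dinorlabdane-6α,13-diol (C13 epimers) | CC(O)CC[C@@H]1[C@@]2(C)CCCC(C)(C)[C@@H]2[C@@H](O)C[C@@]1(C3)O3
F2 | step 3 | 8α,17-epoxy-6α,13-bis(diethylsilyloxy)-14,15-dinorlabdane | CC[SiH](CC)OC(C)CC[C@@H]1[C@@]2(C)CCCC(C)(C)[C@@H]2[C@@H](O[SiH](CC)CC)C[C@@]1(C3)O3
F3 | step 3 | 13-(diethylsilyloxy)-8α,17-epoxy-14,15-dinorlabdane with a 6α-O–SiEt2–C18 oxasilinane bridge | CC[SiH](CC)OC(C)CC[C@@H]1[C@@]2(C)CCC[C@@](C)(C[Si](CC)(CC)O4)[C@@H]2[C@@H]4C[C@@]1(C3)O3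
F4 | step 3 | 8α,17-epoxy-14,15-dinorlabdane-6α,13,18-triol | CC(O)CC[C@@H]1[C@@]2(C)CCC[C@@](C)(CO)[C@@H]2[C@@H](O)C[C@@]1(C3)O3
F5 | step 11 | allyl (13E,15R)-15-hydroxy-15-[(2R)-3-methyl-5-oxo-2,5-dihydrofuran-2-yl]-6α,8α-bis(triethylsilyloxy)labd-13-en-18-oate | CC1=CC(=O)O[C@H]1[C@H](O)/C=C(\C)CC[C@@H]1[C@@]2(C)CCC[C@@](C)(C(=O)OCC=C)[C@@H]2[C@@H](O[Si](CC)(CC)CC)C[C@@]1(C)O[Si](CC)(CC)CC
F6 | step 9 | allyl (13E)-15-[methoxy(methyl)amino]-15-oxo-6α,8α-bis(triethylsilyloxy)labd-13-en-18-oate | CON(C)C(=O)/C=C(\C)CC[C@@H]1[C@@]2(C)CCC[C@@](C)(C(=O)OCC=C)[C@@H]2[C@@H](O[Si](CC)(CC)CC)C[C@@]1(C)O[Si](CC)(CC)CC
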